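Early times in the flasks below raise the first question: how does the pace follow the free catalyst?

| flask | starting material | coupling partner | free catalyst | target | time |
|---|---|---|---|---|---|
| autumn | 80.0 mM | 88.0 mM | 0.160 mM |  |  |
| spring | 32.0 mM | 40.0 mM | 0.160 mM |  |  |
| summer | 80.0 mM | 88.0 mM | 0.320 mM |  |  |
| dawn | 80.0 mM | 88.0 mM | 0.160 mM | 40.0 mM | 20 min |

| run | time / min | [target] / mM |
|---|---|---|
| autumn run | 2.9 | 9.1 |
| autumn run | 5.7 | 17.3 |
| autumn run | 8.6 | 23.4 |
| autumn run | 11 | 28.4 |
| autumn run | 14 | 30.5 |
| autumn run | 17 | 33.7 |
| autumn run | 20 | 35.1 |
| spring run | 2.9 | 5.5 |
| spring run | 5.7 | 9.1 |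
| spring run | 8.6 | 13.0 |
| spring run | 11 | 14.6 |
| spring run | 14 | 16.5 |
| spring run | 17 | 18.6 |
| spring run | 20 | 17.5 |
| summer run | 2.9 | 17.6 |
| summer run | 5.7 | 32.8 |
| summer run | 8.6 | 40.1 |
| summer run | 11 | 43.0 |
| summer run | 14 | 43.2 |
| summer run | 17 | 44.0 |
| summer run | 20 | 44.0 |

(each reading ± 0.6 mM)

- Overall: starting material + coupling partner -> target, with free catalyst as catalyst.
- Constant volume, constant temperature.
- The analysis sees a species whether free or bound.
- An order is taken over about fifteen percent of the charge, up and down.
- A share of target counts the target that was charged too.

1. order of the initial rate in [free catalyst], near the charge of the autumn run, the rate being that where two percent of its starting material are target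
2. target in the dawn run at 20 min, as a share of the starting material charged

At the first reading the summer run, with twice the free catalyst of the autumn run, holds 22.0 % of its starting material as target, against 11.4 % in the autumn run. Those two readings put the order at about 0.952.

Does catalyst then merely rescale the time axis? Selwyn's test asks this: curves should coincide at equal catalyst × time. They do not, since the summer run at 8.6 min holds 50.1 %, more than the 42.1 % of the autumn run at 17 min. Some loss therefore runs on the clock, not on catalyst turnovers.

Could target be the brake instead? The spring run at 20 min holds 54.7 % of its charge and reads no gain over its previous reading. The summer run at 2.9 min reads the same amount of target within the scatter, 22.0 % of its own larger charge, yet its next interval reads 0.894 of its opening pace. So I treat target as a bystander.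

The dawn run is the autumn recipe plus target equal to 50.0 % of the starting material. The autumn run gives 43.9 % as its made share, the target formed by 20 min over the starting material charged. Adding the two, I expect a dawn share of 93.9 %.

The forecast gives an order of 0.97 (0.8 to 1.15) and a dawn share of 72 % (59 % to 87 %), holding that “the stall depends on the ratio”.

The flask gives an order of 0.98 and a dawn share of 92.9 %.

    free catalyst + starting material → catalyst-substrate complex (3342 M⁻¹ min⁻¹)
    catalyst-substrate complex + coupling partner → loaded catalyst (480.0 M⁻¹ min⁻¹)
    loaded catalyst → target + free catalyst (660.0 min⁻¹)
    starting material + coupling partner ⇌ idle substrate-reagent adduct, settled at all times (15.30 M⁻¹)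
    2 starting material → homo dimer (6.360 M⁻¹ min⁻¹)

The made share of the dawn run is 42.9 %, beside the 43.9 % read from the autumn run. The passing of starting material into homo dimer holds that share down. The dawn flask without that step reaches 113 %, higher than the 92.9 % with it, and its made share becomes 63.3 %.

The runs were computed with constants of no real substance, noise included.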